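Conventions: germacrane numbering is used throughout (ring C1–C10, lactone O on C6, lactone carbons C11–C13 on C7, methyls C14 on C10 and C15 on C4); α is the face of H7, β the opposite face.
Assumption: hydroboration (step 3) is not expected to control C11; compounds 5–8 and 11–14 are drawn as the (11S) epimers, and any (11R) material is carried along because C11 becomes trigonal in step 11.

## Analysis of the target

The target is a germacranolide: a cyclodeca-1(10),4-diene trans-fused at C6–C7 to an α-methylene-γ-butyrolactone (O–C6, C7–C11(=C13)–C12=O). The ring alkenes are both trisubstituted, C1=C10 Z and C4=C5 E. Four contiguous stereocentres, C6 (R), C7 (S), C8 (R) and C9 (R), carry substituents on alternating faces: O6 α, C11 β, O8 α, O9 β. O9 bears an acetate and O8 a (2S,3S)-2,3-dimethyloxirane-2-carboxylate with two more stereocentres. Sensitive groups are the methylene lactone (Michael acceptor, incompatible with hydrides, enolates and irradiation), the epoxide, the 1,5-diene (transannular cyclisation with acid, Cope rearrangement on heating) and the two different esters on neighbouring oxygens (acyl migration, translactonisation to O8). The difficulty is a strained ten-membered ring with two defined alkene geometries next to a stereotetrad whose two secondary oxygens must be told apart. The strategy rests on two observations. The arc C5–C6–C7–C8–C9–C10, with C14 on C10, oxygen on C9 and the three-carbon unit on C7, is the ring of carvone. The diene C1=C10/C4=C5 is the formal metathesis product of the C5=C10 bond of that cyclohexenone and the C1=C4 bond of 1-methylcyclobutene, which supplies C1–C4 and C15.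

## Retrosynthetic reasoning

**C8–O acyl bond.** Target 25 is cut at the O8 ester into alcohol 19 and epoxy acid 23. The epoxy ester would not survive the enolate, hydride or thermal steps, so it goes on last. The forward step must acylate a hindered secondary alcohol with an α-quaternary acid faster than the neighbouring acetate migrates. Acid 23 goes back through epoxy alcohol 22 and allylic alcohol 21 to ester 20; an asymmetric epoxidation of the Z-alkene sets both epoxide centres.

**O9 acetate and the silyl ethers.** 19 goes back through 18 and 17 to bis-silyl ether 16. No skeletal bond is cut. The two oxygens are told apart by a robust silyl group on O8 (present from the start) and a labile one on O9 (put on after the C9 reduction).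

**C11=C13.** 16 is traced to the saturated α-methyl lactone 14 through selenide 15. The conjugated methylene would not survive irradiation, 200 °C or a hydride, so it is carried as a methyl group. The trans ring fusion directs the syn-elimination away from H7.

**C9–H.** 14 and 13 go back to dienone 12. The C9 centre is set by hydride addition next to the C8 silyloxy group, after the ring is formed.

**The ten-membered ring (C1–C4 and C5–C10 reconnected).** 12 is the cycloreversion product of tricyclic ketone 11. This replaces a medium ring by a cyclohexanone carrying a bicyclo[2.2.0]hexane, whose strain drives the forward opening. The forward reaction must break C1–C4, then C5–C10, through the chair 1,4-diyl with C9 axial and C6 equatorial. Because the trans-lactone freezes the six-membered ring, only the adduct with the cyclobutane on the α face offers that chair. On a cis-fused bicycle a fusion substituent that is axial on one ring is equatorial on the other: C14 (β, axial on the cyclohexanone) is equatorial on the diyl ring, and H5 (β, equatorial on the cyclohexanone) is axial on it.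

**C1–C10 and C4–C5 (retro-[2+2]).** 11 is cut into enone lactone 8 and 1-methylcyclobutene 10. The cut is made here because it leads straight back to a 2-methylcyclohexenone of the carvone type and forms both future alkenes in one operation. 10 comes from methylenecyclobutane 9 by alkene isomerisation.

**The enone lactone.** 8 is opened at C12–O6 to diol 7. The C6–O bond of 7 is cut back to 5 (γ-hydroxylation through dienol ether 6). The C12–O bond of 5 is cut back to 3 (hydroboration through borane 4). The C8–O bond is cut back through 2 to (S)-carvone 1. The order is deliberate. The C8 silyloxy group goes on first because it shields the α′-position and leaves C6–H as the accessible acidic site. The isopropenyl alkene is hydroborated before any dienol ether is made, so that it can neither aromatise the ring nor compete for peracid. It is also gone before irradiation, where it would add intramolecularly to the enone.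

## Alternatives that were turned down

**Alternative 1:** C7–C8 is cut. An open-chain aldehyde A1 carries C8 as the formyl group and a 3-(bromomethyl)butenolide at C6. Zinc or indium metal would give an allylmetal that attacks the aldehyde through C7 and delivers A2.
- For: one step closes the ring, makes C7 and C8 and creates the exocyclic methylene. No selenium chemistry is needed, and O8 emerges free for the epoxy ester while O9 is already protected. On end-game economy this is stronger than the chosen route.
- Against: A1 needs both trisubstituted alkenes (one Z, one E) and the C6 and C9 centres built one by one in an acyclic chain, well over a dozen steps. The cyclisation must fix C7 relative to C6 and C8 relative to C7 in a ten-membered transition state, at high dilution, with an epimerisable α-alkoxy aldehyde.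
- Comparison: the chosen route takes C7 from carvone, sets C6 and C8 on a six-membered ring and forms the medium ring by a unimolecular, strain-driven step with no entropic penalty.

**Alternative 2:** C5–C6 is cut. An (E)-alkenyl iodide aldehyde A3 would be cyclised with CrCl2 and catalytic NiCl2, and the C6 alkoxide would close the lactone on the methyl ester to give A4.
- For: the alkenyl iodide keeps its geometry, so 4E is secured before ring closure and 1(10)Z is built separately. This is stronger than the chosen route, where both geometries arise in one thermal step. The coupling tolerates the oxygen functions.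
- Against: the C6 configuration is decided during macrocyclisation and only the 6α alkoxide can give the trans-lactone. The C7–C9 triad has to be made acyclically with C7 α to an aldehyde. A large excess of CrCl2 at high dilution is required. A4 lacks C13, so a methylenation is still needed.
- Comparison: the chosen route settles C6 by substrate control on a small ring and reaches its ring precursor in five steps from the chiral pool.

**Alternative 3:** C2–C3 is cut. Allyl sulfone/allyl chloride A5 would be cyclised with KN(SiMe3)2 at high dilution to A6, followed by desulfonylation.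
- For: the new bond is remote from every stereocentre, both alkenes are fixed beforehand and no stereocentre of consequence is formed. On geometric security this is the safest of all four.
- Against: A5 contains all four stereocentres and four different protecting groups and is the longest precursor. Ten-membered closure by displacement of an allylic chloride competes with SN2′ attack and dimerisation. Reductive removal of an allylic sulfone can move the C4=C5 alkene. The lactone still has to be made afterwards by oxidising C12 and closing on O6.
- Comparison: the chosen route is far shorter and trades this security for one stereochemical question, the face of the photocycloaddition.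

Key step: step 7

## Route

Step 1
Reactants: 1 (S)-(+)-carvone
Product: 2 (5R,6R)-6-hydroxy-2-methyl-5-(prop-1-en-2-yl)cyclohex-2-en-1-one (trans-6-hydroxycarvone)
Conditions: NaN(SiMe3)2, THF, −78 °C; 2-(phenylsulfonyl)-3-phenyloxaziridine, −78 °C; aq. NH4Cl
Reagents that add atoms: 2-(phenylsulfonyl)-3-phenyloxaziridine, O=S(=O)(c1ccccc1)N1OC1c1ccccc1
Why: Kinetic deprotonation at the α′-CH2 (future C8) gives the cross-conjugated enolate, which the N-sulfonyloxaziridine hydroxylates at carbon (Davis oxidation); the reagent approaches anti to the neighbouring isopropenyl group, so the new C8–O bond is trans to it.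

Step 2
Reactants: 2 trans-6-hydroxycarvone
Product: 3 (5R,6R)-6-[(tert-butyldimethylsilyl)oxy]-2-methyl-5-(prop-1-en-2-yl)cyclohex-2-en-1-one
Conditions: TBSOTf, 2,6-lutidine, CH2Cl2, −78 to 0 °C
Reagents that add atoms: tert-butyldimethylsilyl triflate, CC(C)(C)[Si](C)(C)OS(=O)(=O)C(F)(F)F
Why: Standard silylation of a secondary alcohol; a silyl ether is chosen because it offers no activated γ-hydrogen to the excited enone in step 7 and shields C8–H from base in step 4.

Step 3
Reactants: 3 silyl ether of trans-6-hydroxycarvone
Product: 5 (5R,6R)-6-[(tert-butyldimethylsilyl)oxy]-5-[(2S)-1-hydroxypropan-2-yl]-2-methylcyclohex-2-en-1-one, via alkylborane 4 (not isolated)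
Conditions: 9-BBN, THF, 0 °C to rt; NaBO3·4H2O, H2O, rt
Reagents that add atoms: sodium perborate tetrahydrate, O.O.O.O.[Na+].[O-]OB=O; 9-borabicyclo[3.3.1]nonane, B1C2CCCC1CCC2 (boron kept only in 4)
Why: Anti-Markovnikov hydroboration of the 1,1-disubstituted alkene by a hindered dialkylborane, which should be faster than reduction of the conjugated, α-silyloxy-flanked ketone; perborate oxidises the C–B bond without the strongly basic peroxide that would epoxidise the enone. C11 is formed here without reliable control (see assumption).

Step 4
Reactants: 5 primary alcohol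
Product: 7 (4R,5S,6R)-6-[(tert-butyldimethylsilyl)oxy]-4-hydroxy-5-[(2S)-1-hydroxypropan-2-yl]-2-methylcyclohex-2-en-1-one, via bis-silyl dienol ether 6 (not isolated)
Conditions: Me3SiCl, KN(SiMe3)2, THF, −78 °C; mCPBA, NaHCO3, CH2Cl2, −20 °C; 1 M HCl, THF, 0 °C
Reagents that add atoms: 3-chloroperbenzoic acid, OOC(=O)c1cccc(Cl)c1; chlorotrimethylsilane, C[Si](C)(C)Cl (silicon kept only in 6)
Why: The hindered base removes a γ-hydrogen at C6, since the only α′-hydrogen is tertiary and shielded by the silyloxy group; the through-conjugated silyl dienol ether is then oxidised at its terminal carbon (vinylogous Rubottom oxidation). In the cyclohexadiene the C8 silyloxy group avoids the neighbouring C9 silyloxy group by going pseudoaxial, which makes the trans C7 side chain pseudoaxial too, so the peracid should attack C6 anti to it and give the 6α-alcohol.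

Step 5
Reactants: 7 hydroxy enone diol
Product: 8 (3S,3aS,4R,7aR)-4-[(tert-butyldimethylsilyl)oxy]-3,6-dimethyl-3a,4-dihydro-1-benzofuran-2,5(3H,7aH)-dione (trans-fused enone lactone: C5=C10 enone, C9 ketone, 8α-OTBS, 11α-methyl)
Conditions: TEMPO (cat.), PhI(OAc)2, CH2Cl2, rt
Reagents that add atoms: none
Why: Oxoammonium oxidation takes the primary alcohol to the aldehyde, which is trapped by the 6α-hydroxyl as a lactol and oxidised on to the lactone (oxidative lactonisation of a 1,4-diol); the C6–O bond is not touched, so the trans fusion follows from step 4.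

Step 6
Reactants: 9 methylenecyclobutane
Product: 10 1-methylcyclobutene
Conditions: Na on Al2O3 (cat.), neat, 5 °C; spinning-band distillation
Reagents that add atoms: none
Why: Base-catalysed allylic isomerisation; the equilibrium favours the endocyclic trisubstituted alkene, and a basic catalyst avoids the cyclobutyl cation rearrangements of acid catalysis.

Step 7
Reactants: 8 trans-fused enone lactone; 10 1-methylcyclobutene
Product: 11 cis-anti-cis photoadduct: cyclobutane C5–C4–C1–C10 fused on the α face of the cyclohexanone ring of 8 (C4 with C15 bonded to C5, C1 bonded to C10, C14 β, outer cyclobutane C1–C2–C3–C4 anti to the six-membered ring, 8α-OTBS, lactone unchanged)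
Conditions: hν (366 nm), 10 (15 equiv), CH2Cl2, −40 °C, Ar
Reagents that add atoms: none
Why: Excitation of the n,π* band of 8 gives, after intersystem crossing, the twisted triplet enone, which adds to alkene 10 through a triplet 1,4-biradical that closes after spin inversion; the closest known reaction type is the intermolecular enone–alkene [2+2] photocycloaddition, including its use with cyclobutenes ahead of thermal ring opening. The one new ring, the cyclobutane C5–C4–C1–C10, is closed by radical recombination and is cis-fused to the six-membered ring, because a bond made axially at C5 can only reach C10 on the same face. The methyl-bearing alkene carbon C4 should end on the β-carbon C5 (head-to-tail, as for isobutene and other electron-rich 1,1-disubstituted alkenes), since the alternative must join the two fully substituted carbons C4 and C10, a biradical closure that is slow and reverts. C5 is set by the half-chair that the trans-lactone imposes: the pyramidalised β-carbon takes the new bond axially, antiperiplanar to the axial H6, that is on the α face, and C10 follows from the cis closure with its methyl β. C1 and C4 are cis by the ring of 10 and anti to the six-membered ring because the cyclobutene approaches with its CH2–CH2 edge turned away. The step needs head-to-tail regiochemistry and the α face: the four new centres disappear in step 8, but only the α-adduct places C9 axial and C6 equatorial on the diyl of that step, whereas the β-adduct would lead to the 1(10)E,4Z diene. Light of 366 nm excites only the enone and spares the product ketone, and the saturated lactone and the silyl ether offer no alkene and no activated γ-hydrogen to the excited state.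

Step 8
Reactants: 11 cis-anti-cis photoadduct
Product: 12 (1(10)Z,4E,11S)-8α-[(tert-butyldimethylsilyl)oxy]-9-oxogermacra-1(10),4-dien-12,6α-olide
Conditions: PhMe (5 mM, degassed), 2,6-di-tert-butyl-4-methylphenol (cat.), base-washed sealed tube, 200 °C
Reagents that add atoms: none
Why: Thermal cycloreversion of a bicyclo[2.2.0]hexane: the strained central C1–C4 bond breaks first and the cyclohexane-1,4-diyl then cleaves C5–C10, the most substituted bond and the one α to the carbonyl, giving both ring alkenes. With the six-membered ring held as a chair by the trans-lactone, the only chair diyl has C9 axial and C6 equatorial, so C9 ends cis to C2 (1(10)Z) and C6 trans to C3 (4E). C6, C7, C8 and C11 are not touched.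

Step 9
Reactants: 12 Z,E-dienone
Product: 13 (1(10)Z,4E,11S)-8α-[(tert-butyldimethylsilyl)oxy]-9β-hydroxygermacra-1(10),4-dien-12,6α-olide
Conditions: LiBH(sBu)3, THF, −78 °C; aq. NH4Cl
Reagents that add atoms: none
Why: The hindered borohydride should add to the carbonyl and not to C1 of the twisted, α-methylated Z-enone, and it leaves the lactone alone at −78 °C. Felkin–Anh addition anti to the C8 silyloxy group gives the 8,9-threo, (9R) alcohol.

Step 10
Reactants: 13 9β-alcohol
Product: 14 (1(10)Z,4E,11S)-8α-[(tert-butyldimethylsilyl)oxy]-9β-[(triethylsilyl)oxy]germacra-1(10),4-dien-12,6α-olide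
Conditions: Et3SiOTf, 2,6-lutidine, CH2Cl2, −78 °C
Reagents that add atoms: triethylsilyl triflate, CC[Si](CC)(CC)OS(=O)(=O)C(F)(F)F
Why: Silylation under amine-buffered conditions forms no alkoxide, so the C8 silyl group cannot migrate; the triethylsilyl ether withstands the amide base of step 11 and is later removed in the presence of the tert-butyldimethylsilyl ether.

Step 11
Reactants: 14 bis-silyl ether
Product: 16 (1(10)Z,4E)-8α-[(tert-butyldimethylsilyl)oxy]-9β-[(triethylsilyl)oxy]germacra-1(10),4,11(13)-trien-12,6α-olide, via selenide 15 (not isolated)
Conditions: LiN(iPr)2, THF, −78 °C; PhSeSePh, HMPA, −78 to −40 °C; aq. NH4Cl; then mCPBA, CH2Cl2, −78 °C; iPr2NH, −78 °C to rt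
Reagents that add atoms: none
Why: Selenenylation of the lactone enolate followed by selenoxide syn-elimination; the diselenide does not add to the ring alkenes, and the cold peracid oxidises selenium much faster than it epoxidises them. In the trans-fused lactone selenium enters on the β face, trans to H7, so only a methyl hydrogen is syn to the selenoxide and the exocyclic alkene results.

Step 12
Reactants: 16 methylene lactone bis-silyl ether
Product: 17 (1(10)Z,4E)-8α-[(tert-butyldimethylsilyl)oxy]-9β-hydroxygermacra-1(10),4,11(13)-trien-12,6α-olide
Conditions: PPTS, MeOH/CH2Cl2, 0 °C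
Reagents that add atoms: none
Why: Mild acid methanolysis cleaves the triethylsilyl ether much faster than the hindered tert-butyldimethylsilyl ether; the acid is too weak to trigger transannular cyclisation, and methanol does not add to the methylene lactone without base.

Step 13
Reactants: 17 9β-alcohol
Product: 18 (1(10)Z,4E)-9β-acetoxy-8α-[(tert-butyldimethylsilyl)oxy]germacra-1(10),4,11(13)-trien-12,6α-olide
Conditions: Ac2O, pyridine, DMAP (cat.), CH2Cl2, 0 °C to rt
Reagents that add atoms: acetic anhydride, CC(=O)OC(C)=O
Why: Nucleophile-catalysed acetylation of the only free hydroxyl.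

Step 14
Reactants: 18 9-acetate 8-silyl ether
Product: 19 (1(10)Z,4E)-9β-acetoxy-8α-hydroxygermacra-1(10),4,11(13)-trien-12,6α-olide
Conditions: HF·pyridine, pyridine, THF, 0 °C to rt
Reagents that add atoms: none
Why: Buffered fluoride desilylation; the medium is slightly acidic, which should keep the acetate on O9 and the lactone on O6.

Step 15
Reactants: 20 methyl (Z)-2-methylbut-2-enoate (methyl angelate)
Product: 21 (Z)-2-methylbut-2-en-1-ol
Conditions: iBu2AlH, CH2Cl2, −78 to 0 °C; Rochelle salt
Reagents that add atoms: none
Why: 1,2-Reduction of an unsaturated ester to the allylic alcohol by an aluminium hydride, without change of alkene geometry.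

Step 16
Reactants: 21 (Z)-2-methylbut-2-en-1-ol
Product: 22 [(2R,3S)-2,3-dimethyloxiran-2-yl]methanol
Conditions: Ti(OiPr)4 (cat.), D-(−)-diethyl tartrate (cat.), tBuOOH, 4 Å molecular sieves, CH2Cl2, −20 °C
Reagents that add atoms: tert-butyl hydroperoxide, CC(C)(C)OO
Why: Sharpless asymmetric epoxidation; with the D-tartrate the oxygen is delivered to the face that gives the (2R,3S) epoxy alcohol, and the Z geometry fixes the cis relationship of CH2OH and the C3 methyl.

Step 17
Reactants: 22 epoxy alcohol
Product: 23 (2S,3S)-2,3-dimethyloxirane-2-carboxylic acid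
Conditions: TEMPO (cat.), PhI(OAc)2, MeCN/H2O, rt
Reagents that add atoms: water, O
Why: Oxoammonium oxidation to the aldehyde, hydration and second oxidation give the acid; the epoxide centres are untouched (the C2 descriptor changes only because the substituent priorities change).

Step 18
Reactants: 19 8α-alcohol; 23 epoxy acid
Product: 25 (1(10)Z,4E)-9β-acetoxy-8α-{[(2S,3S)-2,3-dimethyloxirane-2-carbonyl]oxy}germacra-1(10),4,11(13)-trien-12,6α-olide (target), via mixed anhydride 24 (not isolated)
Conditions: 2,4,6-trichlorobenzoyl chloride, Et3N, THF, rt; then 19, DMAP, PhMe, rt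
Reagents that add atoms: none
Why: Yamaguchi esterification: the acid is activated as the mixed anhydride and transferred through the acylpyridinium to the hindered alcohol. The acid has no α-hydrogen and cannot epimerise, and the fast acyl transfer in aprotic medium should outrun migration of the O9 acetate.

## Compound list

1 | (S)-(+)-carvone | CC1=CC[C@@H](CC1=O)C(C)=C | starting material
2 | (5R,6R)-6-hydroxy-2-methyl-5-(prop-1-en-2-yl)cyclohex-2-en-1-one | C1C=C(C)C(=O)[C@H](O)[C@H]1C(C)=C | intermediate
3 | (5R,6R)-6-[(tert-butyldimethylsilyl)oxy]-2-methyl-5-(prop-1-en-2-yl)cyclohex-2-en-1-one | C1C=C(C)C(=O)[C@H](O[Si](C)(C)C(C)(C)C)[C@H]1C(C)=C | intermediate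
4 | B-alkyl-9-borabicyclo[3.3.1]nonane from 3 (boron on the terminal carbon of the former isopropenyl group) | C1C=C(C)C(=O)[C@H](O[Si](C)(C)C(C)(C)C)[C@H]1[C@H](C)CB1C2CCCC1CCC2 | intermediate
5 | (5R,6R)-6-[(tert-butyldimethylsilyl)oxy]-5-[(2S)-1-hydroxypropan-2-yl]-2-methylcyclohex-2-en-1-one | C1C=C(C)C(=O)[C@H](O[Si](C)(C)C(C)(C)C)[C@H]1[C@H](C)CO | intermediate
6 | through-conjugated trimethylsilyl dienol ether of 5 with the primary alcohol as trimethylsilyl ether | C1=CC(C)=C(O[Si](C)(C)C)[C@H](O[Si](C)(C)C(C)(C)C)[C@H]1[C@H](C)CO[Si](C)(C)C | intermediate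
7 | (4R,5S,6R)-6-[(tert-butyldimethylsilyl)oxy]-4-hydroxy-5-[(2S)-1-hydroxypropan-2-yl]-2-methylcyclohex-2-en-1-one | O[C@@H]1C=C(C)C(=O)[C@H](O[Si](C)(C)C(C)(C)C)[C@H]1[C@H](C)CO | intermediate
8 | (3S,3aS,4R,7aR)-4-[(tert-butyldimethylsilyl)oxy]-3,6-dimethyl-3a,4-dihydro-1-benzofuran-2,5(3H,7aH)-dione | C[C@@H]1C(=O)O[C@@H]2C=C(C)C(=O)[C@H](O[Si](C)(C)C(C)(C)C)[C@@H]12 | intermediate
9 | methylenecyclobutane | C=C1CCC1 | starting material
10 | 1-methylcyclobutene | CC1=CCC1 | intermediate
11 | cis-anti-cis photoadduct, cyclobutane on the α face (C4–C5 and C1–C10 bonds α, C14 β) | C[C@@H]1C(=O)O[C@@H]2[C@@H]3[C@@]4(C)CC[C@H]4[C@]3(C)C(=O)[C@H](O[Si](C)(C)C(C)(C)C)[C@@H]12 | intermediate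
12 | (1(10)Z,4E,11S)-8α-[(tert-butyldimethylsilyl)oxy]-9-oxogermacra-1(10),4-dien-12,6α-olide | C[C@@H]1C(=O)O[C@@H]2/C=C(\C)CC/C=C(/C)C(=O)[C@H](O[Si](C)(C)C(C)(C)C)[C@@H]12 | intermediate
13 | (1(10)Z,4E,11S)-8α-[(tert-butyldimethylsilyl)oxy]-9β-hydroxygermacra-1(10),4-dien-12,6α-olide | C[C@@H]1C(=O)O[C@@H]2/C=C(\C)CC/C=C(/C)[C@@H](O)[C@H](O[Si](C)(C)C(C)(C)C)[C@@H]12 | intermediate
14 | (1(10)Z,4E,11S)-8α-[(tert-butyldimethylsilyl)oxy]-9β-[(triethylsilyl)oxy]germacra-1(10),4-dien-12,6α-olide | C[C@@H]1C(=O)O[C@@H]2/C=C(\C)CC/C=C(/C)[C@@H](O[Si](CC)(CC)CC)[C@H](O[Si](C)(C)C(C)(C)C)[C@@H]12 | intermediate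
15 | 11β-(phenylselanyl) derivative of 14 (selenium trans to H7, 11-methyl α) | C[C@]1([Se]c3ccccc3)C(=O)O[C@@H]2/C=C(\C)CC/C=C(/C)[C@@H](O[Si](CC)(CC)CC)[C@H](O[Si](C)(C)C(C)(C)C)[C@@H]12 | intermediate
16 | (1(10)Z,4E)-8α-[(tert-butyldimethylsilyl)oxy]-9β-[(triethylsilyl)oxy]germacra-1(10),4,11(13)-trien-12,6α-olide | C=C1C(=O)O[C@@H]2/C=C(\C)CC/C=C(/C)[C@@H](O[Si](CC)(CC)CC)[C@H](O[Si](C)(C)C(C)(C)C)[C@@H]12 | intermediate
17 | (1(10)Z,4E)-8α-[(tert-butyldimethylsilyl)oxy]-9β-hydroxygermacra-1(10),4,11(13)-trien-12,6α-olide | C=C1C(=O)O[C@@H]2/C=C(\C)CC/C=C(/C)[C@@H](O)[C@H](O[Si](C)(C)C(C)(C)C)[C@@H]12 | intermediate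
18 | (1(10)Z,4E)-9β-acetoxy-8α-[(tert-butyldimethylsilyl)oxy]germacra-1(10),4,11(13)-trien-12,6α-olide | C=C1C(=O)O[C@@H]2/C=C(\C)CC/C=C(/C)[C@@H](OC(C)=O)[C@H](O[Si](C)(C)C(C)(C)C)[C@@H]12 | intermediate
19 | (1(10)Z,4E)-9β-acetoxy-8α-hydroxygermacra-1(10),4,11(13)-trien-12,6α-olide | C=C1C(=O)O[C@@H]2/C=C(\C)CC/C=C(/C)[C@@H](OC(C)=O)[C@H](O)[C@@H]12 | intermediate
20 | methyl (Z)-2-methylbut-2-enoate (methyl angelate) | C/C=C(/C)C(=O)OC | starting material
21 | (Z)-2-methylbut-2-en-1-ol | C/C=C(/C)CO | intermediate
22 | [(2R,3S)-2,3-dimethyloxiran-2-yl]methanol | OC[C@@]1(C)O[C@H]1C | intermediate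
23 | (2S,3S)-2,3-dimethyloxirane-2-carboxylic acid | OC(=O)[C@@]1(C)O[C@H]1C | intermediate
24 | (2S,3S)-2,3-dimethyloxirane-2-carboxylic 2,4,6-trichlorobenzoic anhydride | O=C(OC(=O)c1c(Cl)cc(Cl)cc1Cl)[C@@]1(C)O[C@H]1C | intermediate
25 | (1(10)Z,4E)-9β-acetoxy-8α-{[(2S,3S)-2,3-dimethyloxirane-2-carbonyl]oxy}germacra-1(10),4,11(13)-trien-12,6α-olide, CNP0304643.2 | C=C1C(=O)O[C@@H]2/C=C(\C)CC/C=C(/C)[C@@H](OC(C)=O)[C@H](OC(=O)[C@@]3(C)O[C@H]3C)[C@@H]12 | target

## Step count and least certain steps

Total: 18 steps. Longest linear sequence: 14 steps (steps 1–5, 7–14 and 18). Step 6 and steps 15–17 are side branches.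

**Step 7 (key step).** The most likely failure is leakage in the cycloaddition: bonding on the β face, head-to-head orientation, trans-fused closure, or hydrogen abstraction from the allylic positions of 10. The preference for the α face is stereoelectronic only, and the α face also carries the bulky silyl ether next to the carbonyl. A β-adduct carried forward would be converted in step 8 into the 1(10)E,4Z diene, so 11 must be isomerically pure. Fallback: set out from 8 and remove the silyl group with HF·pyridine to give the free 8α-hydroxy enone lactone F1, whose α face is less encumbered. Irradiate F1 with 10 under the conditions of step 7 to give the hydroxy photoadduct F2. Silylate F2 with TBSOTf and 2,6-lutidine to return to the route at 11.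

**Step 8.** The most likely failure is over-reaction in the hot zone: Cope rearrangement of the cis,trans-1,5-diene to a divinylcyclohexanone, competing cleavage of C2–C3 in the diyl, and epimerisation at C8 or Z to E isomerisation of the enone, all because the product is an enolisable, conjugated α-silyloxy ketone at 200 °C. Fallback: open the ring at the alcohol oxidation level. Set out from 11 and reduce the ketone with NaBH4 in MeOH to the 9-hydroxy photoadduct F3. The 9α epimer from attack on the β face is drawn, but the configuration does not matter. Thermolyse F3 as in step 8 to the cyclodecadienol F4. Oxidise F4 with Dess–Martin periodinane and NaHCO3 to return at 12.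

**Step 9.** The most likely failure is poor facial selectivity, because the conformation of the ten-membered ring and not the Felkin–Anh preference may decide which carbonyl face is open; conjugate reduction at C1 is the second risk. Fallback: set out from 12 and, if the reduction delivers mainly the (9S) alcohol, which is the compound F4 described under step 8, invert it by Mitsunobu reaction (4-nitrobenzoic acid, PPh3, diisopropyl azodicarboxylate, THF) to the (9R) 4-nitrobenzoate F5. Methanolysis of F5 (K2CO3, MeOH, 0 °C) returns to the route at 13.

**Step 4.** The most likely failures are enolisation at C8–H instead of C6–H, which would lead to oxidation at the wrong carbon, and peracid attack at C10 or on the β face of C6. Kinetic site selection between a hindered but intrinsically more acidic α′-hydrogen and the γ-hydrogens is hard to predict. Fallback: use thermodynamic instead of kinetic enolisation, through the dienol ester known from the 6-hydroxylation of steroidal 4-en-3-ones. Set out from 5 and heat with isopropenyl acetate and catalytic TsOH to the through-conjugated dienol acetate F6, in which the primary alcohol is acetylated as well. Oxidise F6 with buffered mCPBA to the 6α-hydroxy enone acetate F7. Methanolysis of F7 (K2CO3, MeOH) returns at 7.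

**Step 3.** The most likely failure is competing 1,2-reduction of the enone carbonyl by the borane during the slow hydroboration of a 1,1-disubstituted alkene. Fallback: take the carbonyl out of play first. Set out from 3 and reduce with NaBH4 and CeCl3·7H2O in MeOH to the allylic alcohol F8 (either C9 epimer). Hydroborate F8 with 9-BBN and oxidise with NaOH/H2O2 to the diol F9. Oxidise the allylic alcohol of F9 selectively with MnO2 in CH2Cl2 to return at 5.

## Further compounds

F1 | step 7 | (3S,3aR,4R,7aR)-4-hydroxy-3,6-dimethyl-3a,4-dihydro-1-benzofuran-2,5(3H,7aH)-dione | C[C@@H]1C(=O)O[C@@H]2C=C(C)C(=O)[C@H](O)[C@@H]12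
F2 | step 7 | 8α-hydroxy analogue of photoadduct 11 (free hydroxyl in place of the silyl ether) | C[C@@H]1C(=O)O[C@@H]2[C@@H]3[C@@]4(C)CC[C@H]4[C@]3(C)C(=O)[C@H](O)[C@@H]12
F3 | step 8 | 9α-hydroxy derivative of photoadduct 11 (ketone reduced) | C[C@@H]1C(=O)O[C@@H]2[C@@H]3[C@@]4(C)CC[C@H]4[C@]3(C)[C@H](O)[C@H](O[Si](C)(C)C(C)(C)C)[C@@H]12
F4 | step 8 | (1(10)Z,4E,11S)-8α-[(tert-butyldimethylsilyl)oxy]-9α-hydroxygermacra-1(10),4-dien-12,6α-olide (C9 epimer of 13) | C[C@@H]1C(=O)O[C@@H]2/C=C(\C)CC/C=C(/C)[C@H](O)[C@H](O[Si](C)(C)C(C)(C)C)[C@@H]12
F5 | step 9 | 9β-(4-nitrobenzoyloxy) derivative of 13 | C[C@@H]1C(=O)O[C@@H]2/C=C(\C)CC/C=C(/C)[C@@H](OC(=O)c3ccc(cc3)[N+](=O)[O-])[C@H](O[Si](C)(C)C(C)(C)C)[C@@H]12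
F6 | step 4 | through-conjugated dienol acetate of 5 with the primary alcohol acetylated | C1=CC(C)=C(OC(C)=O)[C@H](O[Si](C)(C)C(C)(C)C)[C@H]1[C@H](C)COC(C)=O
F7 | step 4 | primary acetate of diol 7 | O[C@@H]1C=C(C)C(=O)[C@H](O[Si](C)(C)C(C)(C)C)[C@H]1[C@H](C)COC(C)=O
F8 | step 3 | allylic alcohol from 1,2-reduction of 3 (either C9 epimer) | C1C=C(C)C(O)[C@H](O[Si](C)(C)C(C)(C)C)[C@H]1C(C)=C
F9 | step 3 | diol from hydroboration of F8 (either C9 epimer) | C1C=C(C)C(O)[C@H](O[Si](C)(C)C(C)(C)C)[C@H]1[C@H](C)CO
A1 | alternative 1 | open-chain (Z,E)-dienal with 9-O-(4-methoxybenzyl) group and 3-(bromomethyl)butenolide at C6 | O=C[C@H](OCc1ccc(OC)cc1)/C(C)=C\CC/C(C)=C/[C@H]1OC(=O)C(CBr)=C1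
A2 | alternative 1 | 9-O-(4-methoxybenzyl)-8-hydroxy germacranolide with complete skeleton | C=C1C(=O)O[C@@H]2/C=C(\C)CC/C=C(/C)[C@@H](OCc3ccc(OC)cc3)[C@H](O)[C@@H]12
A3 | alternative 2 | open-chain (E)-alkenyl iodide with C6 aldehyde and C12 methyl ester | I/C=C(\C)CC/C=C(/C)[C@@H](O[Si](c1ccccc1)(c1ccccc1)C(C)(C)C)[C@H](OCc1ccc(OC)cc1)[C@@H](CC(=O)OC)C=O
A4 | alternative 2 | trans-fused ten-membered γ-lactone with 8-O-(4-methoxybenzyl) and 9-O-(tert-butyldiphenylsilyl) groups | C1C(=O)O[C@@H]2/C=C(\C)CC/C=C(/C)[C@@H](O[Si](c3ccccc3)(c3ccccc3)C(C)(C)C)[C@H](OCc3ccc(OC)cc3)[C@@H]12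
A5 | alternative 3 | open-chain C2 allylic chloride with C3 phenylsulfonyl group | ClC/C=C(/C)[C@@H](O[Si](c1ccccc1)(c1ccccc1)C(C)(C)C)[C@H](OCc1ccc(OC)cc1)[C@@H](C(=C)CO[Si](C)(C)C(C)(C)C)[C@H](O[Si](C)(C)C(C)(C)C)/C=C(\C)CS(=O)(=O)c1ccccc1
A6 | alternative 3 | C3-phenylsulfonyl (1(10)Z,4E)-cyclodecadiene, mixture at C3 | C1(S(=O)(=O)c2ccccc2)C/C=C(/C)[C@@H](O[Si](c2ccccc2)(c2ccccc2)C(C)(C)C)[C@H](OCc2ccc(OC)cc2)[C@@H](C(=C)CO[Si](C)(C)C(C)(C)C)[C@H](O[Si](C)(C)C(C)(C)C)/C=C1\C
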